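**Plan**
- Numbering: lactone O1, C2 (carbonyl), C3, C4 (Br), C5, exocyclic C6 (iodine), carbinol carbon C1'.
- Cuts, in retrosynthetic order: O1–C5 and C6–I (iodolactonisation of a 2-en-4-ynoic acid); C2 back to a vinyl group; C2–C3 and C4–Br across the C3=C4 bond; C1'–C(alkyne) of a diynone.
- Enabling feature: the C1' oxygen and the C4 bromine lie cis on the tetrasubstituted C3=C4 bond, so a five-membered ring C1'–O–Mg–C4=C3 can hold that geometry while the C2 carbon enters at C3 from the far side.
- Forward order: the chain is joined first (C4 diyne plus C4 acyl unit), then the temporary oxamagnesacycle forms and is opened by bromine, and the lactone ring closes last (5-exo-dig).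
- Stereochemistry: (R)-C1' from Ru-catalysed asymmetric transfer hydrogenation; the C3=C4 geometry from chelate-controlled anti vinylmagnesiation and retentive bromination; (E)-C5=C6 from anti iodolactonisation.

Key step: step 3

**Route**

Step 1
Reactants: 1 1,4-bis(trimethylsilyl)buta-1,3-diyne; 2 N-methoxy-N-methylbutanamide
Product: 5 8-(trimethylsilyl)octa-5,7-diyn-4-one, via lithium 4-(trimethylsilyl)buta-1,3-diynide 3 (not isolated), via lithium hemiaminal alkoxide 4 (not isolated)
Conditions: MeLi·LiBr (1.0 equiv), Et2O, rt; then 2, THF, −78 to 0 °C; inverse quench into cold 1 M aq. HCl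
Reagents that add atoms: none
Why: MeLi·LiBr cleaves only one C–Si bond of the bis-silyl diyne, and acylation of the resulting acetylide by the Weinreb amide (Weinreb ketone synthesis) stops at the chelated adduct 4, which releases the ynone only in the acidic quench that also keeps the liberated hydroxylamine protonated and off the ynone.

Step 2
Reactants: 5 8-(trimethylsilyl)octa-5,7-diyn-4-one
Product: 6 (4R)-8-(trimethylsilyl)octa-5,7-diyn-4-ol
Conditions: Ru(p-cymene)[(R,R)-TsDPEN] (2 mol %, from RuCl(p-cymene)[(R,R)-TsDPEN] and KOH), i-PrOH, rt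
Reagents that add atoms: none
Why: Noyori asymmetric transfer hydrogenation of an alkynyl ketone, in which the alkyne takes the place of the aryl group of an aryl ketone in the Ru–H/N–H transition state, so the (R,R)-catalyst should give the (R)-carbinol that becomes C1', and the propargylic alcohol is too poor a hydride donor to reverse the reduction.

Step 3
Reactants: 6 (4R)-8-(trimethylsilyl)octa-5,7-diyn-4-ol; 7 vinylmagnesium chloride
Product: 10 (4R,5Z)-6-bromo-5-ethenyl-8-(trimethylsilyl)oct-5-en-7-yn-4-ol, via chloromagnesium diynolate 8 (not isolated), via 1,2-oxamagnesole chelate 9 (not isolated)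
Conditions: vinylmagnesium chloride (3.5 equiv), THF/toluene, 0 to 60 °C; then NBS (4 equiv), THF, −78 to −20 °C; aq. Na2S2O3/NH4Cl
Reagents that add atoms: N-bromosuccinimide, O=C1CCC(=O)N1Br (bromine at C4; the ethenyl carbons come from reactant 7)
Why: One equivalent of Grignard reagent deprotonates the carbinol, and the magnesium alkoxide 8 binds a second equivalent whose vinyl group adds to the proximal alkyne carbon C3 while magnesium bonds to C4 on the alkoxide side, a net anti addition. The closest known reaction is the hydroxyl-directed anti carbomagnesiation of propargylic alcohols with vinyl Grignard reagents followed by halogen quench, applied here to a silyl-capped conjugated diynol. The only ring formed is the 2,5-dihydro-1,2-oxamagnesole 9, closed through the C4–Mg bond in a 5-endo-dig sense and opened again when NBS replaces C4–Mg by C4–Br with retention. The one new stereo-element, the C3=C4 geometry (bromine cis to C1', vinyl cis to the C5 alkyne), is set by this chelate ring, and the C1' centre is not touched. The step needs vinyl delivery to C3, reaction at the proximal alkyne only and anti addition; chelation to the C1' alkoxide secures all three, and the distal alkyne is out of reach of the alkoxide, capped by SiMe3 and stabilises the C4–Mg bond. NBS is used in excess because the remaining vinylmagnesium chloride is brominated as well.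

Step 4
Reactants: 10 (4R,5Z)-6-bromo-5-ethenyl-8-(trimethylsilyl)oct-5-en-7-yn-4-ol
Product: 11 (4R,5Z)-6-bromo-5-ethenyloct-5-en-7-yn-4-ol
Conditions: K2CO3 (0.3 equiv), MeOH, 0 °C
Reagents that add atoms: none
Why: Base-catalysed methanolysis of the alkynyl C–Si bond (protodesilylation of a silylalkyne) is fast at 0 °C, and it is placed before C2 becomes a carbonyl group so that methoxide never meets a β-bromo enal or enoate open to addition–elimination at C4.

Step 5
Reactants: 11 (4R,5Z)-6-bromo-5-ethenyloct-5-en-7-yn-4-ol
Product: 12 (2E)-3-bromo-2-[(1R)-1-hydroxybutyl]pent-2-en-4-ynal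
Conditions: OsO4 (2 mol %), NaIO4 (4 equiv), 2,6-lutidine (2 equiv), dioxane/H2O 3:1, rt
Reagents that add atoms: osmium tetroxide, O=[Os](=O)(=O)=O; sodium periodate NaIO4, [Na+].[O-]I(=O)(=O)=O (the aldehyde oxygen, relayed through osmium)
Why: Lemieux–Johnson oxidation, in which OsO4 should dihydroxylate the unhindered monosubstituted vinyl group far faster than the tetrasubstituted, bromine-deactivated C3=C4 bond or the alkyne, NaIO4 cleaves the diol in the same flask to the C2 aldehyde, and 2,6-lutidine holds back ketol formation.

Step 6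
Reactants: 12 (2E)-3-bromo-2-[(1R)-1-hydroxybutyl]pent-2-en-4-ynal
Product: 13 (2E)-3-bromo-2-[(1R)-1-hydroxybutyl]pent-2-en-4-ynoic acid
Conditions: NaClO2, NaH2PO4, 2-methyl-2-butene, t-BuOH/H2O, 0 °C to rt
Reagents that add atoms: sodium chlorite NaClO2, [Na+].[O-]Cl=O
Why: Pinnick oxidation takes the enal to the acid without touching the secondary alcohol, the terminal alkyne or the alkene geometry, since 2-methyl-2-butene removes the hypochlorous acid that would otherwise attack the π bonds.

Step 7
Reactants: 13 (2E)-3-bromo-2-[(1R)-1-hydroxybutyl]pent-2-en-4-ynoic acid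
Product: 14 (5E)-4-bromo-3-[(1R)-1-hydroxybutyl]-5-(iodomethylidene)furan-2(5H)-one
Conditions: I2 (3 equiv), NaHCO3 (3 equiv), MeCN, 0 °C to rt, dark
Reagents that add atoms: iodine, II
Why: Iodolactonisation of a 2-en-4-ynoic acid: the C2 carboxylate, held cis to the alkyne by the C3=C4 geometry, opens the iodonium ion of the terminal alkyne at the internal carbon C5 (5-exo-dig, Markovnikov) anti to iodine, which puts iodine trans to O1 and so gives the (E)-iodomethylidene, while the C1' hydroxyl sits trans to the alkyne and cannot compete.

**Compound list**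

1 | 1,4-bis(trimethylsilyl)buta-1,3-diyne | C[Si](C)(C)C#CC#C[Si](C)(C)C | starting material
2 | N-methoxy-N-methylbutanamide | CCCC(=O)N(C)OC | starting material
3 | lithium 4-(trimethylsilyl)buta-1,3-diyn-1-ide | [Li]C#CC#C[Si](C)(C)C | intermediate
4 | lithium 4-[methoxy(methyl)amino]-8-(trimethylsilyl)octa-5,7-diyn-4-olate | CCCC(O[Li])(N(C)OC)C#CC#C[Si](C)(C)C | intermediate
5 | 8-(trimethylsilyl)octa-5,7-diyn-4-one | CCCC(=O)C#CC#C[Si](C)(C)C | intermediate
6 | (4R)-8-(trimethylsilyl)octa-5,7-diyn-4-ol | CCC[C@@H](O)C#CC#C[Si](C)(C)C | intermediate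
7 | vinylmagnesium chloride | C=C[Mg]Cl | starting material
8 | chloromagnesium (4R)-8-(trimethylsilyl)octa-5,7-diyn-4-olate | CCC[C@@H](O[Mg]Cl)C#CC#C[Si](C)(C)C | intermediate
9 | (5R)-4-ethenyl-5-propyl-3-[(trimethylsilyl)ethynyl]-2,5-dihydro-1,2-oxamagnesole | CCC[C@@H](O1)C(C=C)=C(C#C[Si](C)(C)C)[Mg]1 | intermediate
10 | (4R,5Z)-6-bromo-5-ethenyl-8-(trimethylsilyl)oct-5-en-7-yn-4-ol | CCC[C@@H](O)/C(C=C)=C(\Br)C#C[Si](C)(C)C | intermediate
11 | (4R,5Z)-6-bromo-5-ethenyloct-5-en-7-yn-4-ol | CCC[C@@H](O)/C(C=C)=C(\Br)C#C | intermediate
12 | (2E)-3-bromo-2-[(1R)-1-hydroxybutyl]pent-2-en-4-ynal | CCC[C@@H](O)/C(C=O)=C(\Br)C#C | intermediate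
13 | (2E)-3-bromo-2-[(1R)-1-hydroxybutyl]pent-2-en-4-ynoic acid | CCC[C@@H](O)/C(C(=O)O)=C(\Br)C#C | intermediate
14 | (5E)-4-bromo-3-[(1R)-1-hydroxybutyl]-5-(iodomethylidene)furan-2(5H)-one | CCC[C@@H](O)C1=C(Br)/C(=C\I)OC1=O | target

**Step count**

Total steps: 7. Longest linear sequence: 7 steps (1 to 14).

**Steps most likely to fail**

Step 3. The halogen quench may erode the selectivity of the chelate: excess vinylmagnesium chloride competes for NBS, and the alkynyl-substituted alkenylmagnesium may be brominated through its cumulenic form at the silylated terminus or with loss of geometry. The fallback sets out from 6 and returns at 10. The magnesacycle is formed as before but trapped with Bu3SnCl, and work-up and chromatography should give (4R,5Z)-5-ethenyl-6-(tributylstannyl)-8-(trimethylsilyl)oct-5-en-7-yn-4-ol F1. Freed from all Grignard reagent, this stannane should undergo ipso bromodestannylation with NBS in MeCN/CH2Cl2 at 0 °C with retention, giving 10.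

Step 7. Ring closure may leak into the 6-endo-dig mode (an iodopyranone), and the (E)-iodide may isomerise or take up more iodine under excess I2 and light. The fallback sets out from 13 and returns at 14. Anti oxymercuration of the alkyne by the carboxylate with Hg(OCOCF3)2 and NaHCO3 in CH2Cl2 is strongly Markovnikov, hence 5-exo; exchange with aqueous NaCl should give the isolable (5E)-4-bromo-5-[(chloromercurio)methylidene]-3-[(1R)-1-hydroxybutyl]furan-2(5H)-one F3, with mercury trans to O1. Iododemercuration with I2 in CH2Cl2/pyridine at 0 °C replaces mercury by iodine with retention and gives 14.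

Step 5. Osmylation of the conjugated vinyl group may be slow, and the electrophilic bromo-enynal may over-oxidise or degrade while it sits with aqueous periodate. The fallback sets out from 11 and returns at 12. Upjohn dihydroxylation (OsO4 cat., N-methylmorpholine N-oxide, acetone/H2O, 0 °C) is stopped at (3E,4R)-3-(1-bromoprop-2-yn-1-ylidene)heptane-1,2,4-triol F2 (both C2 epimers), which is isolated. Criegee cleavage of its 1,2-diol with Pb(OAc)4 in dry CH2Cl2 at −20 °C over solid NaHCO3 then gives 12 without exposure to water or excess oxidant.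

Further compounds
F1 | step 3 | (4R,5Z)-5-ethenyl-6-(tributylstannyl)-8-(trimethylsilyl)oct-5-en-7-yn-4-ol | CCC[C@@H](O)/C(C=C)=C(\[Sn](CCCC)(CCCC)CCCC)C#C[Si](C)(C)C
F2 | step 5 | (3E,4R)-3-(1-bromoprop-2-yn-1-ylidene)heptane-1,2,4-triol (C2 epimers) | CCC[C@@H](O)/C(C(O)CO)=C(\Br)C#C
F3 | step 7 | (5E)-4-bromo-5-[(chloromercurio)methylidene]-3-[(1R)-1-hydroxybutyl]furan-2(5H)-one | CCC[C@@H](O)C1=C(Br)/C(=C\[Hg]Cl)OC1=O
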